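**Retrosynthetic overview**

- Feature: the γ-lactone ring (O1, C2 carbonyl, C3, C4, C5) carries the same 3,4,5-trimethoxybenzyl group on C3 and on C4, trans and both R. Benzylic carbon C7' (on C3) is β to C2 and benzylic carbon C7 (on C4) is β to C5; with C5 raised to the carboxyl level, the six carbons C7'–C3(–C2)–C4(–C5)–C7 are those of one achiral 2,3-dimethylenesuccinate.
- Disconnections: lactone ⇒ C2-symmetric (2R,3R)-diol ⇒ (2R,3R)-dibenzylsuccinate diester ⇒ both aryl–CH2 bonds and both α C–H bonds at once, from dimethyl 2,3-dimethylenesuccinate and two arylboronic acids by rhodium/BINAP conjugate arylation with enantioselective protonation.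
- Diene diester ⇒ zinc 1,4-debromination of dimethyl 2,3-bis(bromomethyl)maleate ⇒ NBS bromination of dimethyl 2,3-dimethylmaleate ⇒ 2,3-dimethylmaleic anhydride.
- Ring order: skeleton and both stereocentres are built open-chain; the only ring formed, the lactone, is closed last by oxidation of the diol.

Key step: step 4

Assumption: (R)-BINAP is taken as the ligand hand that protonates each rhodium enolate to the (R) centre in step 4; the sense depends only on the ligand hand, so (S)-BINAP is used instead should the first run show the opposite sign of rotation.

Step 1
Reactants: 1 2,3-dimethylmaleic anhydride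
Product: 2 dimethyl 2,3-dimethylmaleate [dimethyl (Z)-2,3-dimethylbut-2-enedioate]
Conditions: MeOH (solvent), H2SO4 (cat.), reflux
Reagents that add atoms: methanol, CO
Why: Acid-catalysed ring opening of the anhydride and Fischer esterification of the half ester in a large excess of methanol should drive the equilibrium to the diester, whose Z geometry is inherited from the ring.

Step 2
Reactants: 2 dimethyl 2,3-dimethylmaleate
Product: 3 dimethyl (Z)-2,3-bis(bromomethyl)but-2-enedioate
Conditions: NBS (2.2 equiv), AIBN (cat.), PhCF3, reflux
Reagents that add atoms: N-bromosuccinimide, O=C1CCC(=O)N1Br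
Why: Wohl–Ziegler bromination: each methyl group is allylic to the tetrasubstituted alkene, so radical-chain hydrogen abstraction and bromine transfer should put one bromine on each, a CH2Br group being less prone to a second abstraction than the remaining CH3; any E isomer formed by reversible bromine-atom addition is carried along, since both geometries give the same diene in step 3.

Step 3
Reactants: 3 dimethyl (Z)-2,3-bis(bromomethyl)but-2-enedioate
Product: 4 dimethyl 2,3-dimethylenesuccinate
Conditions: Zn dust (activated), THF, 0 °C; cold aqueous wash, solution kept with BHT and used the same day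
Reagents that add atoms: none
Why: Reductive 1,4-elimination: zinc inserts into one allylic C–Br bond and the allylzinc so formed expels the second bromide through the alkene (vinylogous β-elimination, as in the zinc debromination of 1,4-dibromobut-2-enes to 1,3-dienes); the product is kept cold, dilute and inhibited because such diene diesters dimerise by Diels–Alder reaction and polymerise on standing.

Step 4
Reactants: 4 dimethyl 2,3-dimethylenesuccinate; 5 (3,4,5-trimethoxyphenyl)boronic acid (excess)
Product: 7 dimethyl (2R,3R)-2,3-bis(3,4,5-trimethoxybenzyl)succinate, via mono-arylated methylenesuccinate 6 (not isolated)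
Conditions: Rh(acac)(C2H4)2 (cat.), (R)-BINAP (cat.), B(OH)3, 1,4-dioxane/H2O (20:1), 90 °C, 4 added slowly by syringe pump; meso diester removed by chromatography
Reagents that add atoms: (3,4,5-trimethoxyphenyl)boronic acid (5), COc1cc(B(O)O)cc(OC)c1OC
Why: Proposed new method: Rh(acac)(C2H4)2 and (R)-BINAP give Rh(OH)(BINAP) (monovalent rhodium), which takes the aryl group from 5 by transmetallation; ArRh(BINAP) inserts a CH2= terminus of 4 with the aryl on the methylene carbon and rhodium on the ester-bearing carbon (an oxa-π-allyl that is also a dienolate), C-protonation at that α-carbon by B(OH)3/water gives 6 and returns Rh(OH)(BINAP), and 6, a 3-substituted itaconate, runs through the same cycle a second time to 7. The closest known reaction type is the rhodium/BINAP conjugate arylation with enantioselective protonation of itaconates and 2-benzylacrylates by arylboron reagents; new are the 1,3-diene-2,3-diester as acceptor and the twofold course in one flask. No ring closes in this step; two aryl–CH2 bonds and two α C–H bonds form. Both stereocentres (C2 and C3 of 7) are set in the protonation of the rhodium enolate, each under control of the BINAP pocket, which leaves one enolate face open to the proton donor; in the second round the neighbouring centre carries CO2Me and CH2Ar groups of similar size, so its own bias should be small, and a wrongly set centre should appear mostly as the meso diester, a diastereomer that is separated, so that the C2-symmetric product should be of higher enantiomeric purity than a single protonation event would give. The step needs α- and not γ-protonation of the first dienolate and no migration of the alkene of 6 into conjugation with both esters: proton delivery to the O-bound enolate should go through a six-membered array to the adjacent α-carbon (kinetic α-protonation, as with dienolates in general), and the boric-acid-buffered medium without added base, together with slow addition of cold 4 so that bimolecular Diels–Alder dimerisation stays behind the arylation, should secure it.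

Step 5
Reactants: 7 dimethyl (2R,3R)-2,3-bis(3,4,5-trimethoxybenzyl)succinate
Product: 8 (2R,3R)-2,3-bis(3,4,5-trimethoxybenzyl)butane-1,4-diol
Conditions: LiAlH4, THF, 0 °C to rt; H2O/aq. NaOH work-up
Reagents that add atoms: none
Why: Hydride reduction of both esters to primary alcohols; hydride addition to the ester carbonyl is much faster than enolisation, so both α-stereocentres should be carried over unchanged, and the aryl methyl ethers are inert.

Step 6
Reactants: 8 (2R,3R)-2,3-bis(3,4,5-trimethoxybenzyl)butane-1,4-diol
Product: 11 (−)-cubebininolide [(3R,4R)-3,4-bis(3,4,5-trimethoxybenzyl)dihydrofuran-2(3H)-one], via hydroxy aldehyde 9 (not isolated), via lactol 10 (not isolated)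
Conditions: TEMPO (cat.), PhI(OAc)2 (2.5 equiv), CH2Cl2, rt
Reagents that add atoms: none
Why: Oxoammonium oxidation (TEMPO/PhI(OAc)2) of one primary alcohol to the aldehyde, closure to the five-membered lactol and a second oxidation to the lactone; the two carbinols are homotopic by C2 symmetry, so only one lactone can form, and the trans arrangement at C3/C4 is the more stable one and should persist.

**Compound list**

1 | 2,3-dimethylmaleic anhydride (3,4-dimethylfuran-2,5-dione) | CC1=C(C)C(=O)OC1=O | starting material
2 | dimethyl 2,3-dimethylmaleate | COC(=O)/C(C)=C(C)\C(=O)OC | intermediate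
3 | dimethyl (Z)-2,3-bis(bromomethyl)but-2-enedioate | COC(=O)/C(CBr)=C(CBr)\C(=O)OC | intermediate
4 | dimethyl 2,3-dimethylenesuccinate | C=C(C(=O)OC)C(=C)C(=O)OC | intermediate
5 | (3,4,5-trimethoxyphenyl)boronic acid | COc1cc(B(O)O)cc(OC)c1OC | starting material
6 | dimethyl (3R)-2-methylidene-3-(3,4,5-trimethoxybenzyl)butanedioate | COc1cc(C[C@@H](C(=O)OC)C(=C)C(=O)OC)cc(OC)c1OC | intermediate
7 | dimethyl (2R,3R)-2,3-bis(3,4,5-trimethoxybenzyl)succinate | COc1cc(C[C@@H](C(=O)OC)[C@H](C(=O)OC)Cc2cc(OC)c(OC)c(OC)c2)cc(OC)c1OC | intermediate
8 | (2R,3R)-2,3-bis(3,4,5-trimethoxybenzyl)butane-1,4-diol | COc1cc(C[C@@H](CO)[C@H](CO)Cc2cc(OC)c(OC)c(OC)c2)cc(OC)c1OC | intermediate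
9 | (2R,3R)-4-hydroxy-2,3-bis(3,4,5-trimethoxybenzyl)butanal | COc1cc(C[C@@H](CO)[C@H](C=O)Cc2cc(OC)c(OC)c(OC)c2)cc(OC)c1OC | intermediate
10 | (3R,4R)-3,4-bis(3,4,5-trimethoxybenzyl)oxolan-2-ol (lactol, both anomers) | COc1cc(C[C@H]2COC(O)[C@@H]2Cc2cc(OC)c(OC)c(OC)c2)cc(OC)c1OC | intermediate
11 | (−)-cubebininolide, (3R,4R)-3,4-bis(3,4,5-trimethoxybenzyl)dihydrofuran-2(3H)-one | COc1cc(C[C@H]2COC(=O)[C@@H]2Cc2cc(OC)c(OC)c(OC)c2)cc(OC)c1OC | target

**Step count**

Total steps: 6. Longest linear sequence: 6 steps (1 to 11); boronic acid 5 enters in step 4.

**Steps most likely to fail**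

1. Step 4 (Proposed new method). What may go wrong: γ-protonation of the first dienolate or migration of the alkene at the mono-adduct stage, which ends the sequence at a tetrasubstituted alkene; a substrate bias in the second protonation that favours the meso diastereomer; Diels–Alder dimerisation of the diene outrunning the arylation. Fallback, known chemistry, setting out from 5 and returning to the route at 11: 5 is added under the same Rh(acac)(C2H4)2/B(OH)3 conditions, with the appropriate BINAP enantiomer as found in a separate two-run screen, to commercial dimethyl itaconate, the established substrate class, to give dimethyl (R)-2-(3,4,5-trimethoxybenzyl)succinate F1. LiAlH4 reduces it to (R)-2-(3,4,5-trimethoxybenzyl)butane-1,4-diol F2. Oxidative lactonisation (TEMPO/PhI(OAc)2 or Ag2CO3 on Celite) should take place at the less hindered carbinol and give mainly the β-substituted lactone (R)-4-(3,4,5-trimethoxybenzyl)dihydrofuran-2(3H)-one F3, the regioisomer being separated. Deprotonation with LiN(SiMe3)2 in THF at −78 °C and alkylation with 3,4,5-trimethoxybenzyl bromide should occur anti to the C4 substituent and give trans-lactone 11. One catalyst-controlled protonation and one substrate-controlled alkylation then replace the two catalyst-controlled protonations.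

2. Step 3. What may go wrong: coupling of the allylzinc with unreacted bromide, conjugate addition of the allylzinc to diene already formed, and polymerisation or dimerisation of the diene during work-up. Fallback setting out from 3 and returning at 4: Na2S·9H2O closes the two cis CH2Br groups of 3 to dimethyl 2,5-dihydrothiophene-3,4-dicarboxylate F4; mCPBA oxidises the sulfide to dimethyl 2,5-dihydrothiophene-3,4-dicarboxylate 1,1-dioxide F5, a storable 3-sulfolene. Heating F5 in dioxane or toluene at about 110 °C under a nitrogen sweep extrudes SO2 (cheletropic elimination) and releases 4 on demand, without any organometallic intermediate.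

3. Step 2. What may go wrong: incomplete second bromination or geminal dibromination, and Z/E scrambling that gives mixtures hard to purify. Fallback setting out from 1 and returning at 3: the bromination is moved onto the ring-locked anhydride, which cannot isomerise. NBS with a radical initiator converts 1 into 3,4-bis(bromomethyl)furan-2,5-dione F6, purified by crystallisation. Methanol at room temperature opens it to (Z)-2,3-bis(bromomethyl)-4-methoxy-4-oxobut-2-enoic acid F7, in which the acid is trans to the remote CH2Br, so that no butenolide can form. Me3SiCHN2 in MeOH/toluene at 0 °C then methylates the acid to give 3.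

Further compounds
F1 | step 4 | dimethyl (R)-2-(3,4,5-trimethoxybenzyl)succinate | COc1cc(C[C@@H](C(=O)OC)CC(=O)OC)cc(OC)c1OC
F2 | step 4 | (R)-2-(3,4,5-trimethoxybenzyl)butane-1,4-diol | COc1cc(C[C@@H](CO)CCO)cc(OC)c1OC
F3 | step 4 | (R)-4-(3,4,5-trimethoxybenzyl)dihydrofuran-2(3H)-one | COc1cc(C[C@H]2COC(=O)C2)cc(OC)c1OC
F4 | step 3 | dimethyl 2,5-dihydrothiophene-3,4-dicarboxylate | COC(=O)C1=C(C(=O)OC)CSC1
F5 | step 3 | dimethyl 2,5-dihydrothiophene-3,4-dicarboxylate 1,1-dioxide | COC(=O)C1=C(C(=O)OC)CS(=O)(=O)C1
F6 | step 2 | 3,4-bis(bromomethyl)furan-2,5-dione | O=C1OC(=O)C(CBr)=C1CBr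
F7 | step 2 | (Z)-2,3-bis(bromomethyl)-4-methoxy-4-oxobut-2-enoic acid | COC(=O)/C(CBr)=C(CBr)\C(=O)O
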